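## Retrosynthetic overview
1. The aroyl ester comes from Pd-catalysed carbonylation of a 4-iodophenol unit onto the C6 alcohol. The oxirane comes from OH-directed epoxidation of an (E,E)-germacradienol. C6 is set by a C8-OH-directed Evans–Tishchenko reduction of the 6-ketone.
2. The ten-membered (E,E)-dienone arises by ring expansion of a five/seven-fused γ-mesyloxy enone. Methyl cuprate delivers C15 to C4, and the resulting enolate breaks the central C4–C10 bond and expels mesylate.
3. The seven-membered enone is closed by aldol condensation of a C6 methyl ketone onto a 2,2-disubstituted cyclopentane-1,3-dione. The C1 leaving group follows by ketone reduction and mesylation.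
4. The C7/C8 pair comes from a catalytic asymmetric anti-allylboration of the dione acetaldehyde. The (E)-γ-isopropylallyl boronate is made by alkyne hydroboration and a Matteson 1,2-shift.
5. Ring order: five-membered ring (bought), seven-membered ring (step 8), ten-membered ring (step 11), oxirane (step 14).

Assumption: germacrane atom labels of the target are used for all intermediates, and CIP descriptors refer to these labels. The labels are C1=C10 alkene, C4–C5 oxirane, C6 ester, C7 isopropyl, C8 OH, C14 on C10 and C15 on C4. The target is (1(10)E,4R,5R,6S,7R,8R), with a trans oxirane. Compounds 1, 2, 5, 7 and 24 are taken to be catalogue chemicals.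

## Route

Step 1
Reactants: 1 2-methylcyclopentane-1,3-dione; 2 allyl bromide
Product: 3 2-allyl-2-methylcyclopentane-1,3-dione
Conditions: NaOH (1 M aq), 2 (1.5 equiv), rt, 24 h
Reagents that add atoms: none
Why: Enolate C-alkylation, in which the fully ionised cyclic 1,3-dione takes the reactive allylic bromide on carbon and gives the still achiral quaternary C10.

Step 2
Reactants: 3 2-allyl-2-methylcyclopentane-1,3-dione
Product: 4 2-(1-methyl-2,5-dioxocyclopentyl)acetaldehyde
Conditions: O3, CH2Cl2, −78 °C; then Me2S, −78 °C → rt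
Reagents that add atoms: ozone [O-][O+]=O
Why: Ozonolysis with reductive work-up cleaves the only alkene to the C8 aldehyde and leaves the dione untouched.

Step 3
Reactants: 5 3-methylbut-1-yne
Product: 6 (E)-2-(3-methylbut-1-enyl)-4,4,5,5-tetramethyl-1,3,2-dioxaborolane
Conditions: pinacolborane, Cp2ZrHCl (5 mol %), Et3N (10 mol %), neat, sealed tube, 60 °C
Reagents that add atoms: pinacolborane [H]B1OC(C)(C)C(C)(C)O1
Why: Catalysed syn hydroboration of a terminal alkyne puts boron on the terminus and gives only the (E)-alkenylboronate.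

Step 4
Reactants: 6 (E)-alkenylboronate; 7 chloroiodomethane
Product: 9 (E)-2-(4-methylpent-2-enyl)-4,4,5,5-tetramethyl-1,3,2-dioxaborolane, via chloromethyl borate 8 (not isolated)
Conditions: 7 (1.5 equiv), n-BuLi (1.4 equiv), THF, −78 °C → rt
Reagents that add atoms: none
Why: Matteson homologation, in which chloromethyllithium adds to boron and the alkenyl group makes a 1,2-metallate shift that expels chloride with the (E)-alkene retained.

Step 5
Reactants: 4 dione acetaldehyde; 9 (E)-γ-isopropylallyl boronate
Product: 11 2-[(2R,3S)-2-hydroxy-3-isopropylpent-4-enyl]-2-methylcyclopentane-1,3-dione, via pinacol borate 10 (not isolated)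
Conditions: (S)-TRIP phosphoric acid (5 mol %), toluene, −30 °C; aq NaHCO3 work-up
Reagents that add atoms: none
Why: Chiral phosphoric acid-catalysed allylboration through a closed chair gives the anti C7/C8 pair from the (E)-boronate; the (S)-acid should select the face giving 8R (by analogy with benzaldehyde and the (R)-acid, the descriptor inverting with ligand ranking), and ketones do not react.

Step 6
Reactants: 11 homoallylic alcohol
Product: 12 C8 tert-butyldimethylsilyl ether of 11
Conditions: TBSOTf, 2,6-lutidine, CH2Cl2, −78 → 0 °C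
Reagents that add atoms: tert-butyldimethylsilyl triflate CC(C)(C)[Si](C)(C)OS(=O)(=O)C(F)(F)F
Why: Silylation with the reactive triflate protects the hindered C8 alcohol and stops hemiketal formation with the ring ketones.

Step 7
Reactants: 12 silyl ether alkene
Product: 13 2-[(2R,3R)-3-acetyl-2-(tert-butyldimethylsilyloxy)-4-methylpentyl]-2-methylcyclopentane-1,3-dione
Conditions: PdCl2 (10 mol %), CuCl (1 equiv), O2 (1 atm), DMF/H2O 7:1, rt
Reagents that add atoms: water O
Why: Tsuji–Wacker oxidation proceeds by Markovnikov hydroxypalladation of the terminal alkene and gives the C6 methyl ketone without touching C7 or C8.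

Step 8
Reactants: 13 triketone
Product: 15 hydroazulene enedione (7R,8R,10S), via ketol 14 (not isolated)
Conditions: L-phenylalanine (0.5 equiv), (+)-camphorsulfonic acid (0.3 equiv), DMF, 50 °C
Reagents that add atoms: none
Why: Hajos–Parrish-type amine-catalysed intramolecular aldol condensation: the less substituted enamine (C5) attacks a ring carbonyl (attack through C7 cannot dehydrate and reverts), and the L-amino acid plus pseudo-equatorial C7/C8 groups should favour the carbonyl that makes C10 S, any 10-epimer being removed by chromatography.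

Step 9
Reactants: 15 hydroazulene enedione
Product: 16 hydroxy enone (1S,7R,8R,10S) with the C1 hydroxyl cis to the C10 methyl
Conditions: (R)-Me-CBS oxazaborolidine (15 mol %), catecholborane (1.2 equiv), toluene, −78 °C; MeOH, pH 7 buffer
Reagents that add atoms: none
Why: Corey–Bakshi–Shibata reduction: the cyclopentanone should react before the hindered enone, the two faces of C1 differ little (CH3 against CH2), and the (R)-catalyst reads C10 as the large and C2 as the small flank to set 1S.

Step 10
Reactants: 16 hydroxy enone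
Product: 17 C1 mesylate of 16 (1S,7R,8R,10S)
Conditions: MsCl, Et3N, CH2Cl2, 0 °C
Reagents that add atoms: methanesulfonyl chloride CS(=O)(=O)Cl
Why: Sulfonylation through sulfene turns the hindered secondary alcohol into the leaving group with retention at C1.

Step 11
Reactants: 17 mesyloxy enone
Product: 19 (1(10)E,4E,7R,8R)-8-(tert-butyldimethylsilyloxy)germacra-1(10),4-dien-6-one, via lithium enolate 18 (not isolated)
Conditions: Me2CuLi (from MeLi and CuI, 1.2 equiv), Et2O, −40 → 0 °C; then THF/DMPU, 0 °C → rt; aq NH4Cl/NH3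
Reagents that add atoms: lithium dimethylcuprate [Li+].C[Cu-]C
Why: Proposed new method: a conjugate-addition-triggered seven-centre (vinylogous Grob) fragmentation used as a five/seven to ten ring expansion. The cuprate puts C15 on C4 and so generates regiospecifically the C5=C6 enolate, whose electrons re-form C6=O, make C4=C5, break the crowded C4–C10 bond between two quaternary carbons, make C10=C1 and expel mesylate irreversibly. With C1–OMs antiperiplanar to C4–C10 and cis to C14, C9 ends trans to C2 (1(10)E). The enolate held in the seven-membered ring can overlap with C4–C10 only in the rotamer that puts C3 trans to C6 (4E). The C1, C4 and C10 configurations are erased, so the face of methyl delivery does not matter, and the left-over MeCu does not add to the product enone. The closest known reaction types are base-induced enolate-assisted 1,4-fragmentation of γ-sulfonyloxy carbonyl compounds in decalins and cuprate addition to angularly methylated bicyclic enones.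

Step 12
Reactants: 19 silyloxy dienone
Product: 20 (1(10)E,4E,7R,8R)-8-hydroxygermacra-1(10),4-dien-6-one
Conditions: HF·pyridine, pyridine, THF, 0 °C
Reagents that add atoms: none
Why: Buffered fluoride desilylation frees the C8 hydroxyl without acid-induced transannular cyclisation or β-elimination.

Step 13
Reactants: 20 β-hydroxy dienone
Product: 22 (1(10)E,4E,6R,7S,8R)-8-acetoxygermacra-1(10),4-dien-6-ol, via hemiacetal 21 (not isolated)
Conditions: SmI2 (30 mol %), CH3CHO (8 equiv), THF, −10 °C
Reagents that add atoms: acetaldehyde CC=O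
Why: Evans–Tishchenko reduction: the C8 hemiacetal bound to trivalent samarium hands its hydride to C6 through a chair from the C8-O side, which sets the 1,3-anti C6 carbinol (against the peripheral Felkin face) and leaves O8 as acetate and O6 free.

Step 14
Reactants: 22 allylic alcohol
Product: 23 (1(10)E,4R,5R,6S,7S,8R)-8-acetoxy-4,5-epoxygermacr-1(10)-en-6-ol
Conditions: VO(acac)2 (5 mol %), t-BuOOH (1.2 equiv, decane), CH2Cl2, 0 °C
Reagents that add atoms: tert-butyl hydroperoxide CC(C)(C)OO
Why: Hydroxyl-directed vanadium-catalysed epoxidation: only the allylic C4=C5 alkene reacts, and A(1,3) strain with C15 puts H6 in the alkene plane and O6 on the outer face, so peripheral syn delivery gives the threo trans-epoxide (4R,5R).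

Step 15
Reactants: 24 4-iodophenol
Product: 25 tert-butyl(4-iodophenoxy)dimethylsilane
Conditions: TBSCl, imidazole, DMF, rt
Reagents that add atoms: tert-butyldimethylsilyl chloride CC(C)(C)[Si](C)(C)Cl
Why: Silylation masks the phenol so that it cannot compete as a nucleophile in the carbonylation.

Step 16
Reactants: 23 epoxy alcohol; 25 silylated iodophenol
Product: 26 6-O-[4-(tert-butyldimethylsilyloxy)benzoyl] 8-O-acetyl epoxide (4R,5R,6S,7R,8R)
Conditions: Pd(OAc)2 (5 mol %), Xantphos (6 mol %), CO (1 atm), Et3N, DMAP (20 mol %), 25 (1.5 equiv), toluene, 70 °C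
Reagents that add atoms: carbon monoxide [C-]#[O+]
Why: Palladium-catalysed alkoxycarbonylation: oxidative addition of the aryl iodide to zerovalent palladium, CO insertion and DMAP-relayed acyl transfer esterify the only free hydroxyl with retention at C6.

Step 17
Reactants: 26 protected ester
Product: 28 target CNP0319712.1, via phenol acetate 27 (not isolated)
Conditions: K2CO3 (0.5 equiv), MeOH, 0 °C → rt
Reagents that add atoms: none
Why: Base-catalysed methanolysis (Zemplén type): the electron-poor aryl silyl ether falls first, the resulting phenoxide deactivates the hindered C6 aroyl ester, and the C8 acetate is then transesterified selectively.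

## Compound list
1 | 2-methylcyclopentane-1,3-dione | CC1C(=O)CCC1=O | starting material
2 | allyl bromide | C=CCBr | starting material
3 | 2-allyl-2-methylcyclopentane-1,3-dione | C=CCC1(C)C(=O)CCC1=O | intermediate
4 | 2-(1-methyl-2,5-dioxocyclopentyl)acetaldehyde | O=CCC1(C)C(=O)CCC1=O | intermediate
5 | 3-methylbut-1-yne | CC(C)C#C | starting material
6 | (E)-2-(3-methylbut-1-enyl)-4,4,5,5-tetramethyl-1,3,2-dioxaborolane | CC(C)/C=C/B1OC(C)(C)C(C)(C)O1 | intermediate
7 | chloroiodomethane | ClCI | starting material
8 | lithium chloromethyl[(E)-3-methylbut-1-enyl]pinacolatoborate | [Li+].CC(C)/C=C/[B-]1(CCl)OC(C)(C)C(C)(C)O1 | intermediate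
9 | (E)-2-(4-methylpent-2-enyl)-4,4,5,5-tetramethyl-1,3,2-dioxaborolane | CC(C)/C=C/CB1OC(C)(C)C(C)(C)O1 | intermediate
10 | O8-pinacol borate of 11 | C=C[C@H](C(C)C)[C@H](OB1OC(C)(C)C(C)(C)O1)CC1(C)C(=O)CCC1=O | intermediate
11 | 2-[(2R,3S)-2-hydroxy-3-isopropylpent-4-enyl]-2-methylcyclopentane-1,3-dione (7S,8R) | C=C[C@H](C(C)C)[C@H](O)CC1(C)C(=O)CCC1=O | intermediate
12 | C8 TBS ether of 11 (7S,8R) | C=C[C@H](C(C)C)[C@H](O[Si](C)(C)C(C)(C)C)CC1(C)C(=O)CCC1=O | intermediate
13 | 2-[(2R,3R)-3-acetyl-2-(TBS-oxy)-4-methylpentyl]-2-methylcyclopentane-1,3-dione (7R,8R) | CC(=O)[C@H](C(C)C)[C@H](O[Si](C)(C)C(C)(C)C)CC1(C)C(=O)CCC1=O | intermediate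
14 | cis-fused ketol, C4-OH cis to C14 (4S,7R,8R,10S) | O=C1C[C@@]2(O)CCC(=O)[C@@]2(C)C[C@@H](O[Si](C)(C)C(C)(C)C)[C@H]1C(C)C | intermediate
15 | hydroazulene enedione: five-ring C10-C1(=O)-C2-C3-C4, seven-ring C4=C5-C6(=O)-C7(iPr)-C8(OTBS)-C9-C10(CH3) (7R,8R,10S) | O=C1C=C2CCC(=O)[C@@]2(C)C[C@@H](O[Si](C)(C)C(C)(C)C)[C@H]1C(C)C | intermediate
16 | C1 alcohol of 15, OH cis to C14 (1S,7R,8R,10S) | O=C1C=C2CC[C@H](O)[C@@]2(C)C[C@@H](O[Si](C)(C)C(C)(C)C)[C@H]1C(C)C | intermediate
17 | C1 mesylate of 16 (1S,7R,8R,10S) | O=C1C=C2CC[C@H](OS(C)(=O)=O)[C@@]2(C)C[C@@H](O[Si](C)(C)C(C)(C)C)[C@H]1C(C)C | intermediate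
18 | lithium C5=C6 enolate, C14, C15 and OMs cis (1S,4R,7R,8R,10S) | [Li+].[O-]C1=C[C@@]2(C)CC[C@H](OS(C)(=O)=O)[C@@]2(C)C[C@@H](O[Si](C)(C)C(C)(C)C)[C@H]1C(C)C | intermediate
19 | (1(10)E,4E,7R,8R)-8-(TBS-oxy)germacra-1(10),4-dien-6-one | C/C1=C\CC/C(C)=C/C(=O)[C@H](C(C)C)[C@H](O[Si](C)(C)C(C)(C)C)C1 | intermediate
20 | (1(10)E,4E,7R,8R)-8-hydroxygermacra-1(10),4-dien-6-one | C/C1=C\CC/C(C)=C/C(=O)[C@H](C(C)C)[C@H](O)C1 | intermediate
21 | O8 acetaldehyde hemiacetal of 20 (samarium-bound in the flask) | C/C1=C\CC/C(C)=C/C(=O)[C@H](C(C)C)[C@H](OC(C)O)C1 | intermediate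
22 | (1(10)E,4E,6R,7S,8R)-8-acetoxygermacra-1(10),4-dien-6-ol | C/C1=C\CC/C(C)=C/[C@@H](O)[C@H](C(C)C)[C@H](OC(C)=O)C1 | intermediate
23 | (1(10)E,4R,5R,6S,7S,8R)-8-acetoxy-4,5-epoxygermacr-1(10)-en-6-ol | C/C1=C\CC[C@@]2(C)O[C@@H]2[C@@H](O)[C@H](C(C)C)[C@H](OC(C)=O)C1 | intermediate
24 | 4-iodophenol | Oc1ccc(I)cc1 | starting material
25 | tert-butyl(4-iodophenoxy)dimethylsilane | CC(C)(C)[Si](C)(C)Oc1ccc(I)cc1 | intermediate
26 | 6-O-(4-TBS-oxybenzoyl) 8-O-acetyl epoxide (4R,5R,6S,7R,8R) | C/C1=C\CC[C@@]2(C)O[C@@H]2[C@@H](OC(=O)c2ccc(O[Si](C)(C)C(C)(C)C)cc2)[C@H](C(C)C)[C@H](OC(C)=O)C1 | intermediate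
27 | 6-O-(4-hydroxybenzoyl) 8-O-acetyl epoxide | C/C1=C\CC[C@@]2(C)O[C@@H]2[C@@H](OC(=O)c2ccc(O)cc2)[C@H](C(C)C)[C@H](OC(C)=O)C1 | intermediate
28 | CNP0319712.1, (1(10)E,4R,5R,6S,7R,8R)-4,5-epoxy-8-hydroxygermacr-1(10)-en-6-yl 4-hydroxybenzoate | C/C1=C\CC[C@@]2(C)O[C@@H]2[C@@H](OC(=O)c2ccc(O)cc2)[C@H](C(C)C)[C@H](O)C1 | target

## Count and risks
Total steps: 17. Longest linear sequence: 14 (steps 1, 2, 5–14, 16, 17).

Risk 1, step 11 (the proposed new step). The copper/lithium enolate may not fragment, or excess cuprate may add to the product. The fallback sets out from 17 and uncouples the two events with known chemistry. Me2CuLi is added at −78 °C and the mixture is quenched cold with acetic acid, which gives the saturated cis-dimethyl hydroazulenone mesylate F3. This isolated ketone is then deprotonated kinetically at C5 with KN(SiMe3)2 in toluene (0 °C → rt). The free potassium enolate undergoes the known base-induced enolate-assisted 1,4-fragmentation. The route is rejoined at 19.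

Risk 2, step 8. Seven-ring aldol closure may be slow, may give poor C10 selectivity, or may lose the β-silyloxy group. The fallback sets out from 12, before the Wacker step. CH2=CHMgBr/CeCl3 (1 equiv, THF, −78 °C) adds once to a ring ketone to give the vinyl carbinol F1. Ring-closing metathesis with the second-generation Grubbs catalyst (CH2Cl2, reflux) gives the bicyclic tertiary allylic alcohol F2. Oxidative 1,3-transposition with pyridinium chlorochromate, C5H5NH[CrO3Cl], gives the enone. The route is rejoined at 15.

Risk 3, step 13. Retro-aldol cleavage or sluggish hydride transfer may occur in the macrocycle. The fallback sets out from 20. Hydroxyl-directed reduction with Me4NBH(OAc)3 (MeCN/AcOH, −30 °C) gives the 1,3-anti diol F4. The less hindered C8 hydroxyl is then acetylated selectively with AcCl and 2,4,6-collidine in CH2Cl2 at −78 °C. The route is rejoined at 22.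

## Further compounds
F1 | step 8 | 3-hydroxy-2-methyl-3-vinylcyclopentanone carrying the C9–C5 chain of 12 on C10, vinyl cis to C14 | C=C[C@H](C(C)C)[C@H](O[Si](C)(C)C(C)(C)C)C[C@]1(C)C(=O)CC[C@@]1(O)C=C
F2 | step 8 | bicyclic tertiary allylic alcohol, C4(OH)-C5=C6 in the seven-membered ring | O[C@@]12CCC(=O)[C@@]1(C)C[C@@H](O[Si](C)(C)C(C)(C)C)[C@@H](C(C)C)C=C2
F3 | step 11 | saturated cis-4,10-dimethyl hydroazulen-6-one C1 mesylate (1S,4R,7R,8R,10S) | O=C1C[C@@]2(C)CC[C@H](OS(C)(=O)=O)[C@@]2(C)C[C@@H](O[Si](C)(C)C(C)(C)C)[C@H]1C(C)C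
F4 | step 13 | (1(10)E,4E,6R,7R,8R)-germacra-1(10),4-diene-6,8-diol | C/C1=C\CC/C(C)=C/[C@@H](O)[C@H](C(C)C)[C@H](O)C1
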